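**Strategy.** Everything rests on cutting ring A of the flavone at two neighbouring carbons: C8a, which bears O1, and C4a, which bears the C4 carbonyl. An aryne spanning C4a–C8a is inserted into the O–C(acyl) bond of 3-(2,3-dimethoxyphenyl)propiolic acid, forming O1–C8a and C4–C4a in one operation and giving the ortho-hydroxyaryl ynone that only needs pyranone closure. The aryne precursor is an ortho-silylaryl triflate carrying the C5 and C7 oxygens as MOM ethers and the C6 methoxy group; the C5 acetal oxygen, the sole substituent flanking the aryne, dictates the direction of addition. C8 stays C–H and is methoxylated after ring closure.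

Key step: step 7

Remark: flavone numbering (O1, C2–C8a, ring A, ring B) is used for all intermediates; enaminone 16 is drawn as the E isomer, and its geometry has no bearing on the ring closure.

**Route**

Step 1
Reactants: 1 2-methoxyresorcinol; 2 chloromethyl methyl ether
Product: 3 2-methoxy-1,3-bis(methoxymethoxy)benzene
Conditions: MOMCl (2.5 equiv), DIPEA (3 equiv), CH2Cl2, 0 °C → rt
Reagents that add atoms: chloromethyl methyl ether (compound 2), COCCl
Why: Williamson-type O-alkylation of both phenols by the reactive α-chloro ether gives the bis-MOM acetal, which masks the future C5 and C7 oxygens through the basic and organometallic steps and is removed in one acid step at the end.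

Step 2
Reactants: 3 2-methoxy-1,3-bis(methoxymethoxy)benzene
Product: 5 4-methoxy-3,5-bis(methoxymethoxy)phenol, via aryl pinacol boronate 4 (not isolated)
Conditions: [Ir(OMe)(cod)]2 (1.5 mol %), dtbpy (3 mol %), B2pin2 (0.6 equiv), THF, 80 °C; then 30% aq. H2O2, aq. NaOH, 0 °C
Reagents that add atoms: hydrogen peroxide, OO
Why: Iridium-catalysed C–H borylation is sterically governed and should go to the only ring C–H without an ortho substituent (meta to both MOM ethers), and basic peroxide oxidation of the C–B bond then gives the phenol in the same flask.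

Step 3
Reactants: 5 4-methoxy-3,5-bis(methoxymethoxy)phenol
Product: 6 2-bromo-4-methoxy-3,5-bis(methoxymethoxy)phenol
Conditions: NBS (1.0 equiv), CH2Cl2, −78 → −20 °C
Reagents that add atoms: N-bromosuccinimide, O=C1CCC(=O)N1Br
Why: Electrophilic aromatic bromination ortho to the free hydroxyl; the two ortho positions are equivalent by symmetry and the para position is blocked, so one equivalent of NBS in the cold should give a single monobromide.

Step 4
Reactants: 6 2-bromo-4-methoxy-3,5-bis(methoxymethoxy)phenol
Product: 9 4-methoxy-3,5-bis(methoxymethoxy)-2-(trimethylsilyl)phenyl trifluoromethanesulfonate, via aryl trimethylsilyl ether 7 (not isolated), via lithium silylphenoxide 8 (not isolated)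
Conditions: HMDS, THF, 70 °C, volatiles removed; n-BuLi, THF, −100 °C; Tf2O, −100 → −78 °C
Reagents that add atoms: hexamethyldisilazane, C[Si](C)(C)N[Si](C)(C)C; trifluoromethanesulfonic anhydride, O=S(=O)(OS(=O)(=O)C(F)(F)F)C(F)(F)F
Why: O-silylation, bromine–lithium exchange and anionic 1,3 O→C silyl migration (retro-Brook rearrangement) place the silyl group on the carbon next to the phenoxide, which is triflated in the same flask; this is the standard one-pot entry to ortho-silylaryl triflates and MOM ethers tolerate it.

Step 5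
Reactants: 10 2,3-dimethoxybenzaldehyde
Product: 11 1-(2,2-dibromoethenyl)-2,3-dimethoxybenzene
Conditions: CBr4, PPh3, CH2Cl2, 0 °C
Reagents that add atoms: carbon tetrabromide, BrC(Br)(Br)Br
Why: First stage of the Corey–Fuchs reaction, a Wittig-type dibromo-olefination of the aromatic aldehyde by the ylide formed from CBr4 and PPh3.

Step 6
Reactants: 11 1-(2,2-dibromoethenyl)-2,3-dimethoxybenzene
Product: 13 3-(2,3-dimethoxyphenyl)prop-2-ynoic acid, via lithium acetylide 12 (not isolated)
Conditions: n-BuLi (2.2 equiv), THF, −78 °C; CO2 (g), −78 → 0 °C; aq. HCl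
Reagents that add atoms: carbon dioxide, O=C=O
Why: Second stage of the Corey–Fuchs reaction: exchange and elimination (Fritsch–Buttenberg–Wiechell type) turn the dibromo-olefin into the lithium acetylide, which is carboxylated by CO2 and protonated on work-up.

Step 7
Reactants: 9 4-methoxy-3,5-bis(methoxymethoxy)-2-(trimethylsilyl)phenyl trifluoromethanesulfonate; 13 3-(2,3-dimethoxyphenyl)prop-2-ynoic acid
Product: 15 1-[6-hydroxy-3-methoxy-2,4-bis(methoxymethoxy)phenyl]-3-(2,3-dimethoxyphenyl)prop-2-yn-1-one, via aryne 14 (not isolated)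
Conditions: 9 (1.3 equiv), CsF (4 equiv), THF, 80 °C (sealed tube); then sat. aq. NH4Cl, 0 °C
Reagents that add atoms: none
Why: Fluoride strips the trimethylsilyl group and triflate departs to give aryne 14; the carboxylate of 13 adds through oxygen to C8a, and the aryl anion created at C4a attacks its own ester carbonyl through a four-membered alkoxide that opens to the ortho-acyl phenoxide, so O1–C8a and C4–C4a are formed in a single operation. The closest known reaction type is the fluoride-induced formal insertion of arynes into the C–O bond of carboxylic acids to give ortho-hydroxyaryl ketones, an intermolecular counterpart of the anionic Fries rearrangement. No ring is closed and no stereocentre is created; the moderate temperature and the cold, mildly acidic quench are chosen so that the phenoxide is protonated before it can add to the ynone. The selectivity needed is regiochemical: the MOM-protected oxygen at C5 is the only group flanking the aryne, and its inductive pull on the distorted triple bond sends the oxygen nucleophile to the distal carbon C8a and leaves the carbanion beside it at C4a, while C8 is deliberately C–H so that no second flanking oxygen competes. MOM acetals, aryl methyl ethers and the alkyne are inert to CsF.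

Step 8
Reactants: 15 1-[6-hydroxy-3-methoxy-2,4-bis(methoxymethoxy)phenyl]-3-(2,3-dimethoxyphenyl)prop-2-yn-1-one
Product: 17 2-(2,3-dimethoxyphenyl)-6-methoxy-5,7-bis(methoxymethoxy)-4H-chromen-4-one, via enaminone 16 (not isolated)
Conditions: Et2NH (5 equiv), EtOH, rt → 70 °C
Reagents that add atoms: none
Why: Conjugate addition of the secondary amine to the ynone gives enaminone 16, and the ortho phenol then displaces the amine by intramolecular addition–elimination at the β-carbon, which can only form the six-membered pyranone and so avoids the five-membered aurone.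

Step 9
Reactants: 17 2-(2,3-dimethoxyphenyl)-6-methoxy-5,7-bis(methoxymethoxy)-4H-chromen-4-one
Product: 18 8-bromo-2-(2,3-dimethoxyphenyl)-6-methoxy-5,7-bis(methoxymethoxy)-4H-chromen-4-one
Conditions: NBS (1.05 equiv), DMF, 0 °C → rt
Reagents that add atoms: N-bromosuccinimide, O=C1CCC(=O)N1Br
Why: Electrophilic aromatic bromination at C8, the only unsubstituted carbon of ring A, which is activated by the C7 and C5 acetal oxygens and by O1 and is far more nucleophilic than C3 or ring B; NBS in DMF keeps the medium non-acidic for the MOM ethers.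

Step 10
Reactants: 18 8-bromo-2-(2,3-dimethoxyphenyl)-6-methoxy-5,7-bis(methoxymethoxy)-4H-chromen-4-one
Product: 19 2-(2,3-dimethoxyphenyl)-6,8-dimethoxy-5,7-bis(methoxymethoxy)-4H-chromen-4-one
Conditions: NaOMe (25% in MeOH, 10 equiv), CuBr (0.3 equiv), DMF, 110 °C
Reagents that add atoms: sodium methoxide, [Na+].[O-]C
Why: Ullmann-type copper-mediated exchange of an aryl bromide for methoxide, a reaction established on bromoflavones; the MOM ethers and aryl methyl ethers are stable to methoxide.

Step 11
Reactants: 19 2-(2,3-dimethoxyphenyl)-6,8-dimethoxy-5,7-bis(methoxymethoxy)-4H-chromen-4-one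
Product: 20 2-(2,3-dimethoxyphenyl)-5,7-dihydroxy-6,8-dimethoxy-4H-chromen-4-one (5,7-dihydroxy-6,8,2',3'-tetramethoxyflavone)
Conditions: HCl (3 M in MeOH), 50 °C
Reagents that add atoms: none
Why: Acid-catalysed acetal cleavage (transacetalisation to dimethoxymethane) frees the C5 and C7 phenols, while the four aryl methyl ethers and the flavone core are stable to dilute acid.

**Compound list**

1 | 2-methoxyresorcinol (2-methoxybenzene-1,3-diol) | COc1c(O)cccc1O | starting material
2 | chloromethyl methyl ether | COCCl | starting material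
3 | 2-methoxy-1,3-bis(methoxymethoxy)benzene | COCOc1cccc(OCOC)c1OC | intermediate
4 | 2-[4-methoxy-3,5-bis(methoxymethoxy)phenyl]-4,4,5,5-tetramethyl-1,3,2-dioxaborolane | COCOc1cc(B2OC(C)(C)C(C)(C)O2)cc(OCOC)c1OC | intermediate (not isolated)
5 | 4-methoxy-3,5-bis(methoxymethoxy)phenol | COCOc1cc(O)cc(OCOC)c1OC | intermediate
6 | 2-bromo-4-methoxy-3,5-bis(methoxymethoxy)phenol | COCOc1cc(O)c(Br)c(OCOC)c1OC | intermediate
7 | [2-bromo-4-methoxy-3,5-bis(methoxymethoxy)phenoxy]trimethylsilane | COCOc1cc(O[Si](C)(C)C)c(Br)c(OCOC)c1OC | intermediate (not isolated)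
8 | lithium 4-methoxy-3,5-bis(methoxymethoxy)-2-(trimethylsilyl)phenoxide | [Li+].[O-]c1cc(OCOC)c(OC)c(OCOC)c1[Si](C)(C)C | intermediate (not isolated)
9 | 4-methoxy-3,5-bis(methoxymethoxy)-2-(trimethylsilyl)phenyl trifluoromethanesulfonate | COCOc1cc(OS(=O)(=O)C(F)(F)F)c([Si](C)(C)C)c(OCOC)c1OC | intermediate
10 | 2,3-dimethoxybenzaldehyde | COc1cccc(C=O)c1OC | starting material
11 | 1-(2,2-dibromoethenyl)-2,3-dimethoxybenzene | COc1cccc(C=C(Br)Br)c1OC | intermediate
12 | lithium (2,3-dimethoxyphenyl)acetylide | [Li+].[C-]#Cc1cccc(OC)c1OC | intermediate (not isolated)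
13 | 3-(2,3-dimethoxyphenyl)prop-2-ynoic acid | COc1cccc(C#CC(=O)O)c1OC | intermediate
14 | 4-methoxy-3,5-bis(methoxymethoxy)-1,2-didehydrobenzene (aryne) | COCOC1=CC#CC(OCOC)=C1OC | intermediate (not isolated)
15 | 1-[6-hydroxy-3-methoxy-2,4-bis(methoxymethoxy)phenyl]-3-(2,3-dimethoxyphenyl)prop-2-yn-1-one | COc1cccc(C#CC(=O)c2c(O)cc(OCOC)c(OC)c2OCOC)c1OC | intermediate
16 | (2E)-3-(diethylamino)-3-(2,3-dimethoxyphenyl)-1-[6-hydroxy-3-methoxy-2,4-bis(methoxymethoxy)phenyl]prop-2-en-1-one | CCN(CC)/C(=C/C(=O)c1c(O)cc(OCOC)c(OC)c1OCOC)c1cccc(OC)c1OC | intermediate (not isolated)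
17 | 2-(2,3-dimethoxyphenyl)-6-methoxy-5,7-bis(methoxymethoxy)-4H-chromen-4-one | COc1cccc(-c2cc(=O)c3c(OCOC)c(OC)c(OCOC)cc3o2)c1OC | intermediate
18 | 8-bromo-2-(2,3-dimethoxyphenyl)-6-methoxy-5,7-bis(methoxymethoxy)-4H-chromen-4-one | COc1cccc(-c2cc(=O)c3c(OCOC)c(OC)c(OCOC)c(Br)c3o2)c1OC | intermediate
19 | 2-(2,3-dimethoxyphenyl)-6,8-dimethoxy-5,7-bis(methoxymethoxy)-4H-chromen-4-one | COc1cccc(-c2cc(=O)c3c(OCOC)c(OC)c(OCOC)c(OC)c3o2)c1OC | intermediate
20 | 2-(2,3-dimethoxyphenyl)-5,7-dihydroxy-6,8-dimethoxy-4H-chromen-4-one (5,7-dihydroxy-6,8,2',3'-tetramethoxyflavone) | COc1cccc(-c2cc(=O)c3c(O)c(OC)c(O)c(OC)c3o2)c1OC | target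

**Step count and risks**

Total step count: 11. Longest linear sequence: 9 steps (steps 1–4, then 7–11).

Steps most likely to fail:

1. Step 7. Several processes could erode it:
 - protonation of the aryl anion before it reaches the ester carbonyl, which stops at simple O-arylation;
 - thermal loss of CO2 from the propiolate;
 - arylation of the product phenoxide by a second aryne;
 - ring closure of the ynone phenoxide in the hot basic medium in the five-membered sense.

 The fallback sets out from 6 (with 13 as partner) and comes back at 15. Acid 13 is condensed with N,O-dimethylhydroxylamine hydrochloride (EDC·HCl, Et3N, CH2Cl2, 0 °C) to give the Weinreb amide N-methoxy-N-methyl-3-(2,3-dimethoxyphenyl)prop-2-ynamide F1. Bromophenol 6 is treated with n-BuLi (2.1 equiv, THF, −78 °C), which deprotonates the hydroxyl and exchanges bromine for lithium to give lithium 2-lithio-4-methoxy-3,5-bis(methoxymethoxy)phenoxide F2. Addition of F1 and a cold NH4Cl quench should give ynone 15. Here C4–C4a comes from an organolithium acylation and O1–C8a is the phenol oxygen already in place.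

2. Step 10. Possible failures are reductive loss of bromine, slow substitution at the hindered and electron-rich C8, and methoxide attack at C2 that opens the pyranone. The fallback sets out from 18 and comes back at 19. Miyaura borylation (Pd(dppf)Cl2, B2pin2, KOAc, 1,4-dioxane, 90 °C) should give 2-(2,3-dimethoxyphenyl)-6-methoxy-5,7-bis(methoxymethoxy)-8-(4,4,5,5-tetramethyl-1,3,2-dioxaborolan-2-yl)-4H-chromen-4-one F3. Oxidation (H2O2, aq. NaHCO3, THF, 0 °C) gives 2-(2,3-dimethoxyphenyl)-8-hydroxy-6-methoxy-5,7-bis(methoxymethoxy)-4H-chromen-4-one F4. O-Methylation (MeI, K2CO3, acetone, 50 °C) then gives 19.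

3. Step 4. Possible failures are protonation of the aryllithium before the silyl group has migrated, incomplete O→C silyl transfer, and consumption of Tf2O by the solvent instead of the phenoxide. The fallback sets out from 5 and comes back at 9; it replaces halogenation and halogen–metal exchange by directed ortho-metalation and so also bypasses step 3. Phenol 5 is carbamoylated (ClCONEt2, K2CO3, MeCN, 60 °C) to 4-methoxy-3,5-bis(methoxymethoxy)phenyl N,N-diethylcarbamate F5. Lithiation between the carbamate and the neighbouring MOM ether (s-BuLi, TMEDA, THF, −78 °C; both such sites are equivalent) and a TMSCl quench give 4-methoxy-3,5-bis(methoxymethoxy)-2-(trimethylsilyl)phenyl N,N-diethylcarbamate F6. Reductive carbamate cleavage with Cp2Zr(H)Cl (THF, rt) frees 4-methoxy-3,5-bis(methoxymethoxy)-2-(trimethylsilyl)phenol F7. Triflation (PhNTf2, Cs2CO3, MeCN, rt) then gives 9.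

Further compounds
F1 | step 7 | N-methoxy-N-methyl-3-(2,3-dimethoxyphenyl)prop-2-ynamide | COc1cccc(C#CC(=O)N(C)OC)c1OC
F2 | step 7 | lithium 2-lithio-4-methoxy-3,5-bis(methoxymethoxy)phenoxide | [Li+].[Li]c1c([O-])cc(OCOC)c(OC)c1OCOC
F3 | step 10 | 2-(2,3-dimethoxyphenyl)-6-methoxy-5,7-bis(methoxymethoxy)-8-(4,4,5,5-tetramethyl-1,3,2-dioxaborolan-2-yl)-4H-chromen-4-one | COc1cccc(-c2cc(=O)c3c(OCOC)c(OC)c(OCOC)c(B4OC(C)(C)C(C)(C)O4)c3o2)c1OC
F4 | step 10 | 2-(2,3-dimethoxyphenyl)-8-hydroxy-6-methoxy-5,7-bis(methoxymethoxy)-4H-chromen-4-one | COc1cccc(-c2cc(=O)c3c(OCOC)c(OC)c(OCOC)c(O)c3o2)c1OC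
F5 | step 4 | 4-methoxy-3,5-bis(methoxymethoxy)phenyl N,N-diethylcarbamate | CCN(CC)C(=O)Oc1cc(OCOC)c(OC)c(OCOC)c1
F6 | step 4 | 4-methoxy-3,5-bis(methoxymethoxy)-2-(trimethylsilyl)phenyl N,N-diethylcarbamate | CCN(CC)C(=O)Oc1cc(OCOC)c(OC)c(OCOC)c1[Si](C)(C)C
F7 | step 4 | 4-methoxy-3,5-bis(methoxymethoxy)-2-(trimethylsilyl)phenol | COCOc1cc(O)c([Si](C)(C)C)c(OCOC)c1OC
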